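**Plan**

1. Retrosynthetic cuts, in order: the side-chain bond C(OH)–CH(Me) (aldol with 3-pentanone); the oxirane oxygen; then the ring bonds C3–C4 and C1–C6 together. Carbocycle locants: C1 quaternary (pyranone-bearing), C2 =CH, C3 =CMe, C4/C5 oxirane CH/CMe, C6 CH with the side chain.
2. Enabling feature: C1–C6 with methyls on C1, C3 and C5 is a closed (E,Z,E)-1,3,5-trimethylhexatriene whose termini are the two sp3 carbons C1 and C6. A C3=C4 olefination followed by 6π closure C1–C6 therefore builds the ring, and both halves (pyranone–C(Me)=CH–CH(Me)–P and OHC–C(Me)=CH–) come from one enal.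
3. Forward order: ethyl (S)-lactate → enal 5; the pyranone ring is built on one portion of 5 (→ phosphonium salt 13); Wittig/isomerisation/electrocyclisation with a second portion of 5 closes the carbocycle (17); the helper side chain becomes the α-methylene aldehyde (22); oxirane (23); aldol (27).
4. Stereochemistry: C1/C6 cis from disrotation of the E,Z,E-triene. Their absolute sense comes from the lactate-derived silyloxy stereocentre on the C6 substituent, a temporary centre that is oxidised away in step 12. The oxirane forms anti to both ring substituents by steric approach. The side-chain syn diad comes from a (Z)-boron enolate under Ipc reagent control.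

Key step: step 10

Remark: ethyl (S)-lactate, 2-(triphenylphosphoranylidene)propanal, methyl 2-methyl-3-oxopentanoate and 3-pentanone are taken as the commercial starting materials; the (S)-lactate series is the one that the allylic-strain model in step 10 assigns to the ring configuration of the target.

**Step 1**
Reactants: 1 ethyl (S)-lactate
Product: 2 ethyl (2S)-2-[(tert-butyldiphenylsilyl)oxy]propanoate
Conditions: TBDPSCl, imidazole, DMF, 0 °C → rt
Reagents that add atoms: tert-butyl(chloro)diphenylsilane, CC(C)(C)[Si](Cl)(c1ccccc1)c1ccccc1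
Why: Imidazole-promoted silylation of the secondary alcohol is routine and gives a bulky, base- and oxidant-stable ether that later serves as the stereodirecting group, the lactate stereocentre being untouched.

**Step 2**
Reactants: 2 silyloxy ester
Product: 3 (2S)-2-[(tert-butyldiphenylsilyl)oxy]propanal
Conditions: i-Bu2AlH, CH2Cl2, −78 °C; aq. KNaC4H4O6 (tartrate)
Reagents that add atoms: none
Why: Low-temperature i-Bu2AlH reduction of the α-silyloxy ester stops at the aluminium hemiacetal, which releases the configurationally intact aldehyde on work-up (partial ester reduction).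

**Step 3**
Reactants: 3 silyloxy propanal; 4 2-(triphenylphosphoranylidene)propanal
Product: 5 (2E,4S)-4-[(tert-butyldiphenylsilyl)oxy]-2-methylpent-2-enal
Conditions: toluene, 90 °C
Reagents that add atoms: none
Why: Wittig olefination with the stabilised formyl ylide gives the (E)-trisubstituted enal under thermodynamic control, and the hindered conjugated product does not react a second time.

**Step 4**
Reactants: 6 methyl 2-methyl-3-oxopentanoate; 5 silyloxy enal
Product: 8 methyl (6E,8S)-8-[(tert-butyldiphenylsilyl)oxy]-5-hydroxy-2,4,6-trimethyl-3-oxonon-6-enoate (mixture at C2/C4/C5), via keto ester dianion 7 (not isolated)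
Conditions: NaH, THF, 0 °C; n-BuLi, 0 °C; then 5, −78 °C; aq. NH4Cl
Reagents that add atoms: none
Why: The dianion of the β-keto ester reacts at its γ-carbon in a 1,2-aldol addition to the α-branched enal (dianion aldol), and the three stereocentres formed without control are erased in steps 5 and 6.

**Step 5**
Reactants: 8 hydroxy keto ester
Product: 9 methyl (6E,8S)-8-[(tert-butyldiphenylsilyl)oxy]-2,4,6-trimethyl-3,5-dioxonon-6-enoate
Conditions: Dess–Martin periodinane, NaHCO3, CH2Cl2, rt
Reagents that add atoms: none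
Why: Dess–Martin oxidation of the allylic β-hydroxy ketone gives the β,δ-diketo ester under buffered conditions that leave the silyl ether and the (E)-olefin intact.

**Step 6**
Reactants: 9 diketo ester
Product: 10 6-[(2E,4S)-4-[(tert-butyldiphenylsilyl)oxy]pent-2-en-2-yl]-4-hydroxy-3,5-dimethyl-2H-pyran-2-one
Conditions: DBU, toluene, 80 °C
Reagents that add atoms: none
Why: Base-mediated lactonisation of the δ-enol oxygen onto the methyl ester with loss of methanol is the standard closure of β,δ-diketo esters to 4-hydroxy-2-pyranones and forms the heterocycle.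

**Step 7**
Reactants: 10 hydroxypyranone
Product: 11 6-[(2E,4S)-4-[(tert-butyldiphenylsilyl)oxy]pent-2-en-2-yl]-2-methoxy-3,5-dimethyl-4H-pyran-4-one
Conditions: MeOSO2F, CH2Cl2, rt; aq. NaHCO3
Reagents that add atoms: methyl fluorosulfonate, COS(=O)(=O)F
Why: Methylation with a hard oxonium-type electrophile occurs on the lactone carbonyl oxygen of the 4-hydroxy-2-pyranone and, after deprotonation on work-up, gives the 2-methoxy-4-pyranone, the regiochemistry known for this reagent class.

**Step 8**
Reactants: 11 methoxypyranone silyl ether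
Product: 12 6-[(2E,4S)-4-hydroxypent-2-en-2-yl]-2-methoxy-3,5-dimethyl-4H-pyran-4-one
Conditions: Bu4NF, THF, rt
Reagents that add atoms: none
Why: Fluoride-induced desilylation frees the secondary allylic alcohol without touching the methoxypyranone.

**Step 9**
Reactants: 12 pyranone allylic alcohol
Product: 13 [(3E)-4-(6-methoxy-3,5-dimethyl-4-oxo-4H-pyran-2-yl)pent-3-en-2-yl]triphenylphosphonium bromide (either configuration at the phosphorus-bearing carbon)
Conditions: PPh3·HBr, CH2Cl2/MeOH, rt
Reagents that add atoms: triphenylphosphine hydrobromide, Br.c1ccc(cc1)P(c1ccccc1)c1ccccc1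
Why: Acid-promoted substitution of an allylic alcohol by triphenylphosphine is the standard synthesis of allylic phosphonium salts, and phosphorus should attack the secondary terminus instead of the fully substituted pyranone-bearing one, so the conjugated (E)-olefin is kept.

**Step 10**
Reactants: 13 pyranone phosphonium bromide; 5 silyloxy enal
Product: 17 6-[(1R,6S)-6-[(1S)-1-[(tert-butyldiphenylsilyl)oxy]ethyl]-1,3,5-trimethylcyclohexa-2,4-dien-1-yl]-2-methoxy-3,5-dimethyl-4H-pyran-4-one, via ylide 14 (not isolated), via (2E,4E,6E)-triene 15 (not isolated), via (2E,4Z,6E)-triene 16 (not isolated)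
Conditions: NaN(SiMe3)2, THF, −78 → 0 °C; 5, 0 °C → rt; then PdCl2(MeCN)2 (20 mol %), DMF, 65 °C
Reagents that add atoms: none
Why: Deprotonation of 13 gives the pyranone-conjugated allylic ylide 14, whose phosphorus-bearing carbon (C3) olefinates the aldehyde carbon (C4) of 5 to give the trimethyl trienes 15 and 16 (the fully substituted γ-carbon C1 cannot lead to an olefin); divalent palladium then equilibrates the C3=C4 geometry, and the (E,Z,E)-isomer 16 is drained irreversibly by a thermal disrotatory 6π electrocyclisation that forms C1–C6. The closest known reaction types are the Wittig olefination/6π-electrocyclisation annulation of allylic phosphoranes with enals to cyclohexa-1,3-dienes and the PdCl2(MeCN)2-mediated isomerisation–electrocyclisation of all-E polyenyl pyranones. The one ring closure is the six-electron disrotatory closure of the s-cis,Z,s-cis hexatriene to the cyclohexa-2,4-diene. C1 and C6 are created together: both terminal olefins are E, so the pyranone (on C1) and the silyloxyethyl group (on C6) are the outside substituents and disrotation places them cis, while the sense of rotation is set by the (S)-silyloxy stereocentre, whose C–H eclipses the C5=C6 bond (A1,3 strain with the C5 methyl) so that C1 should bond to the face of C6 away from the bulky silyloxy group. The step needs Z geometry at C3=C4 only, which the palladium-mediated equilibration coupled to the irreversible cyclisation should supply, and E geometry at C1=C2 and C5=C6, which comes from the stabilised Wittig reaction of step 3 and from the faster closure of the triene with the small methyl (not the pyranone) inside. The two possible ring diastereomers differ from each other relative to the retained helper stereocentre and are separable, so 17 is carried on as one stereoisomer.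

**Step 11**
Reactants: 17 cyclohexadiene silyl ether
Product: 18 6-[(1R,6S)-6-[(1S)-1-hydroxyethyl]-1,3,5-trimethylcyclohexa-2,4-dien-1-yl]-2-methoxy-3,5-dimethyl-4H-pyran-4-one
Conditions: Bu4NF, THF, rt → 40 °C
Reagents that add atoms: none
Why: Fluoride cleaves the hindered secondary silyl ether, and nothing else in 17 is fluoride- or base-sensitive.

**Step 12**
Reactants: 18 cyclohexadienyl carbinol
Product: 19 6-[(1R,6S)-6-acetyl-1,3,5-trimethylcyclohexa-2,4-dien-1-yl]-2-methoxy-3,5-dimethyl-4H-pyran-4-one
Conditions: Dess–Martin periodinane, NaHCO3, CH2Cl2, 0 °C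
Reagents that add atoms: none
Why: Buffered Dess–Martin oxidation turns the helper carbinol into a methyl ketone (removing the temporary stereocentre) under conditions too mild to enolise toward the allylic ring methine C6.

**Step 13**
Reactants: 19 methyl ketone
Product: 21 1-[(1S,6R)-6-(6-methoxy-3,5-dimethyl-4-oxo-4H-pyran-2-yl)-2,4,6-trimethylcyclohexa-2,4-dien-1-yl]ethenyl trifluoromethanesulfonate, via potassium enolate 20 (not isolated)
Conditions: KN(SiMe3)2, THF, −78 °C; PhNTf2, −78 → 0 °C
Reagents that add atoms: N-phenylbis(trifluoromethanesulfonimide), O=S(=O)(N(c1ccccc1)S(=O)(=O)C(F)(F)F)C(F)(F)F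
Why: Kinetic deprotonation with a bulky amide base takes place at the unhindered methyl group, not at the neopentyl ring methine C6, and O-sulfonylation of the terminal enolate gives the 1,1-disubstituted enol triflate.

**Step 14**
Reactants: 21 enol triflate
Product: 22 2-[(1S,6R)-6-(6-methoxy-3,5-dimethyl-4-oxo-4H-pyran-2-yl)-2,4,6-trimethylcyclohexa-2,4-dien-1-yl]prop-2-enal
Conditions: Pd(PPh3)4 (5 mol %), LiCl, CO (1 atm), Bu3SnH (slow addition), THF, 50 °C
Reagents that add atoms: carbon monoxide, [C-]#[O+]
Why: Reductive carbonylation of alkenyl triflates with CO and a tin hydride under zerovalent palladium catalysis (oxidative addition, CO insertion, hydride transfer to the acylpalladium) is a known formylation and gives the 2-substituted acrolein directly.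

**Step 15**
Reactants: 22 dienyl acrolein
Product: 23 2-[(1R,4R,5S,6S)-4-(6-methoxy-3,5-dimethyl-4-oxo-4H-pyran-2-yl)-2,4,6-trimethyl-7-oxabicyclo[4.1.0]hept-2-en-5-yl]prop-2-enal
Conditions: dimethyldioxirane (1.05 equiv), acetone/CH2Cl2, −40 → −20 °C
Reagents that add atoms: dimethyldioxirane, CC1(C)OO1
Why: The neutral electrophilic dioxirane ignores the electron-poor acrolein and pyranone olefins and should epoxidise the C4=C5 bond of the diene from the face opposite the C6 side chain and the C1 pyranone, because the other diene olefin (C2=C3) abuts the quaternary C1 on both faces; this sets both oxirane stereocentres.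

**Step 16**
Reactants: 23 epoxy acrolein; 24 3-pentanone
Product: 27 2-methoxy-3,5-dimethyl-6-[(1R,4R,5R,6S)-5-[(3R,4R)-3-hydroxy-4-methyl-5-oxohept-1-en-2-yl]-2,4,6-trimethyl-7-oxabicyclo[4.1.0]hept-2-en-4-yl]-4H-pyran-4-one (target), via (Z)-enol borinate 25 (not isolated), via boron aldolate 26 (not isolated)
Conditions: 24, (+)-Ipc2BOTf [from (−)-α-pinene], i-Pr2NEt, CH2Cl2, −78 °C; then 23, −78 → −20 °C; H2O2, MeOH, pH 7 buffer, 0 °C
Reagents that add atoms: none
Why: The (Z)-enol diisopinocampheylborinate adds through a chair Zimmerman–Traxler transition state to give the syn aldol, and the (+)-Ipc ligands are chosen to direct the enolate to the Re face of the aldehyde so that both new side-chain centres are R (reagent-controlled boron aldol).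

**Compound list**

1 | ethyl (S)-lactate | C[C@H](O)C(=O)OCC | starting material
2 | ethyl (2S)-2-[(tert-butyldiphenylsilyl)oxy]propanoate (silyloxy ester) | C[C@H](O[Si](c1ccccc1)(c1ccccc1)C(C)(C)C)C(=O)OCC | intermediate
3 | (2S)-2-[(tert-butyldiphenylsilyl)oxy]propanal (silyloxy propanal) | C[C@H](O[Si](c1ccccc1)(c1ccccc1)C(C)(C)C)C=O | intermediate
4 | 2-(triphenylphosphoranylidene)propanal | CC(C=O)=P(c1ccccc1)(c1ccccc1)c1ccccc1 | starting material
5 | (2E,4S)-4-[(tert-butyldiphenylsilyl)oxy]-2-methylpent-2-enal (silyloxy enal) | C[C@H](O[Si](c1ccccc1)(c1ccccc1)C(C)(C)C)/C=C(\C)C=O | intermediate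
6 | methyl 2-methyl-3-oxopentanoate | CCC(=O)C(C)C(=O)OC | starting material
7 | sodium lithium dianion (bis-enolate) of 6 | CC=C([O-])C(C)=C([O-])OC.[Na+].[Li+] | intermediate (not isolated)
8 | methyl (6E,8S)-8-[(tert-butyldiphenylsilyl)oxy]-5-hydroxy-2,4,6-trimethyl-3-oxonon-6-enoate (hydroxy keto ester) | COC(=O)C(C)C(=O)C(C)C(O)/C(C)=C/[C@H](C)O[Si](c1ccccc1)(c1ccccc1)C(C)(C)C | intermediate
9 | methyl (6E,8S)-8-[(tert-butyldiphenylsilyl)oxy]-2,4,6-trimethyl-3,5-dioxonon-6-enoate (diketo ester) | COC(=O)C(C)C(=O)C(C)C(=O)/C(C)=C/[C@H](C)O[Si](c1ccccc1)(c1ccccc1)C(C)(C)C | intermediate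
10 | 6-[(2E,4S)-4-[(tert-butyldiphenylsilyl)oxy]pent-2-en-2-yl]-4-hydroxy-3,5-dimethyl-2H-pyran-2-one (hydroxypyranone) | O=C1OC(/C(C)=C/[C@H](C)O[Si](c2ccccc2)(c2ccccc2)C(C)(C)C)=C(C)C(O)=C1C | intermediate
11 | 6-[(2E,4S)-4-[(tert-butyldiphenylsilyl)oxy]pent-2-en-2-yl]-2-methoxy-3,5-dimethyl-4H-pyran-4-one (methoxypyranone silyl ether) | COc1oc(/C(C)=C/[C@H](C)O[Si](c2ccccc2)(c2ccccc2)C(C)(C)C)c(C)c(=O)c1C | intermediate
12 | 6-[(2E,4S)-4-hydroxypent-2-en-2-yl]-2-methoxy-3,5-dimethyl-4H-pyran-4-one (pyranone allylic alcohol) | COc1oc(/C(C)=C/[C@H](C)O)c(C)c(=O)c1C | intermediate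
13 | [(3E)-4-(6-methoxy-3,5-dimethyl-4-oxo-4H-pyran-2-yl)pent-3-en-2-yl]triphenylphosphonium bromide (pyranone phosphonium bromide) | COc1oc(/C(C)=C/C(C)[P+](c2ccccc2)(c2ccccc2)c2ccccc2)c(C)c(=O)c1C.[Br-] | intermediate
14 | 2-methoxy-3,5-dimethyl-6-[(2E)-4-(triphenyl-λ5-phosphanylidene)pent-2-en-2-yl]-4H-pyran-4-one (ylide) | COc1oc(/C(C)=C/C(C)=P(c2ccccc2)(c2ccccc2)c2ccccc2)c(C)c(=O)c1C | intermediate (not isolated)
15 | 6-[(2E,4E,6E,8S)-8-[(tert-butyldiphenylsilyl)oxy]-4,6-dimethylnona-2,4,6-trien-2-yl]-2-methoxy-3,5-dimethyl-4H-pyran-4-one | COc1oc(/C(C)=C/C(C)=C/C(C)=C/[C@H](C)O[Si](c2ccccc2)(c2ccccc2)C(C)(C)C)c(C)c(=O)c1C | intermediate (not isolated)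
16 | 6-[(2E,4Z,6E,8S)-8-[(tert-butyldiphenylsilyl)oxy]-4,6-dimethylnona-2,4,6-trien-2-yl]-2-methoxy-3,5-dimethyl-4H-pyran-4-one | COc1oc(/C(C)=C/C(C)=C\C(C)=C\[C@H](C)O[Si](c2ccccc2)(c2ccccc2)C(C)(C)C)c(C)c(=O)c1C | intermediate (not isolated)
17 | 6-[(1R,6S)-6-[(1S)-1-[(tert-butyldiphenylsilyl)oxy]ethyl]-1,3,5-trimethylcyclohexa-2,4-dien-1-yl]-2-methoxy-3,5-dimethyl-4H-pyran-4-one (cyclohexadiene silyl ether; pyranone and silyloxyethyl group cis) | C[C@H](O[Si](c1ccccc1)(c1ccccc1)C(C)(C)C)[C@H]1C(C)=CC(C)=C[C@@]1(C)c1oc(OC)c(C)c(=O)c1C | intermediate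
18 | 6-[(1R,6S)-6-[(1S)-1-hydroxyethyl]-1,3,5-trimethylcyclohexa-2,4-dien-1-yl]-2-methoxy-3,5-dimethyl-4H-pyran-4-one (cyclohexadienyl carbinol) | C[C@H](O)[C@H]1C(C)=CC(C)=C[C@@]1(C)c1oc(OC)c(C)c(=O)c1C | intermediate
19 | 6-[(1R,6S)-6-acetyl-1,3,5-trimethylcyclohexa-2,4-dien-1-yl]-2-methoxy-3,5-dimethyl-4H-pyran-4-one (methyl ketone) | CC(=O)[C@H]1C(C)=CC(C)=C[C@@]1(C)c1oc(OC)c(C)c(=O)c1C | intermediate
20 | potassium enolate of 19 (terminal, CH2=C(O−)–) | [K+].C=C([O-])[C@H]1C(C)=CC(C)=C[C@@]1(C)c1oc(OC)c(C)c(=O)c1C | intermediate (not isolated)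
21 | 1-[(1S,6R)-6-(6-methoxy-3,5-dimethyl-4-oxo-4H-pyran-2-yl)-2,4,6-trimethylcyclohexa-2,4-dien-1-yl]ethenyl trifluoromethanesulfonate (enol triflate) | C=C(OS(=O)(=O)C(F)(F)F)[C@H]1C(C)=CC(C)=C[C@@]1(C)c1oc(OC)c(C)c(=O)c1C | intermediate
22 | 2-[(1S,6R)-6-(6-methoxy-3,5-dimethyl-4-oxo-4H-pyran-2-yl)-2,4,6-trimethylcyclohexa-2,4-dien-1-yl]prop-2-enal (dienyl acrolein) | C=C(C=O)[C@H]1C(C)=CC(C)=C[C@@]1(C)c1oc(OC)c(C)c(=O)c1C | intermediate
23 | 2-[(1R,4R,5S,6S)-4-(6-methoxy-3,5-dimethyl-4-oxo-4H-pyran-2-yl)-2,4,6-trimethyl-7-oxabicyclo[4.1.0]hept-2-en-5-yl]prop-2-enal (epoxy acrolein; oxirane anti to pyranone and side chain) | C=C(C=O)[C@H]1[C@]2(C)O[C@@H]2C(C)=C[C@@]1(C)c1oc(OC)c(C)c(=O)c1C | intermediate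
24 | 3-pentanone | CCC(=O)CC | starting material
25 | (Z)-pent-2-en-3-yl diisopinocampheylborinate, Ipc groups from (−)-α-pinene ((Z)-enol borinate) | C/C=C(\OB([C@H]1C[C@H]2C[C@@H]([C@@H]1C)C2(C)C)[C@H]1C[C@H]2C[C@@H]([C@@H]1C)C2(C)C)CC | intermediate (not isolated)
26 | O-diisopinocampheylboryl derivative of 27 at the side-chain carbinol (boron aldolate) | C=C([C@H](OB([C@H]1C[C@H]2C[C@@H]([C@@H]1C)C2(C)C)[C@H]1C[C@H]2C[C@@H]([C@@H]1C)C2(C)C)[C@@H](C)C(=O)CC)[C@H]1[C@]2(C)O[C@@H]2C(C)=C[C@@]1(C)c1oc(OC)c(C)c(=O)c1C | intermediate (not isolated)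
27 | 2-methoxy-3,5-dimethyl-6-[(1R,4R,5R,6S)-5-[(3R,4R)-3-hydroxy-4-methyl-5-oxohept-1-en-2-yl]-2,4,6-trimethyl-7-oxabicyclo[4.1.0]hept-2-en-4-yl]-4H-pyran-4-one | C=C([C@H](O)[C@@H](C)C(=O)CC)[C@H]1[C@]2(C)O[C@@H]2C(C)=C[C@@]1(C)c1oc(OC)c(C)c(=O)c1C | target

**Step count**

Total: 16 steps. Longest linear sequence: 16 steps (1 → 5 → 13 → 17 → 27), because enal 5 feeds both halves of the key step.

**Steps most likely to fail**

Step 10. The C3=C4 geometry may not equilibrate cleanly under divalent palladium. The Z-triene may leak into [1,7]-hydrogen shifts before it cyclises. Facial discrimination in the ring closure may be low or in the opposite sense; this last point costs material only, since the diastereomers are separable. The fallback sets out from 5 and 6 and returns at 17, and builds the Z-olefin stereospecifically by cross-coupling. Enal 5 is converted by a Stork–Zhao-type iodoolefination (Ph3P+CH(CH3)I I−, NaN(SiMe3)2, THF, −78 °C) into the (Z)-alkenyl iodide F1. Miyaura borylation (B2pin2, PdCl2(dppf), KOPh, toluene, 50 °C) then gives the alkenylboronate F2 with retention. In parallel, commercial (E)-3-iodo-2-methylprop-2-en-1-ol is oxidised (MnO2, CH2Cl2) to the iodo enal F3. With dianion 7 this gives the aldol adduct F4, and the conditions of steps 5, 6 and 7 then give the diketo ester F5, the hydroxypyranone F6 and the pyranone alkenyl iodide F7. Suzuki coupling of F2 with F7 (Pd(PPh3)4, K3PO4, THF/H2O, rt) should give triene 16 as a single geometric isomer, and warming in toluene closes it to 17.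

Step 15. The oxidant may attack the other diene olefin (C2=C3) or the upper face, since electronic and steric preferences of the two trisubstituted olefins pull in opposite directions. The fallback sets out from 22 and returns at 23. Photooxygenation (O2, hν, tetraphenylporphyrin, CH2Cl2, −40 °C) adds singlet oxygen across the diene termini C2 and C5 on the open lower face to give the endoperoxide F8. PPh3 (CH2Cl2, 0 °C) then takes the peroxide oxygen on the secondary carbon C2, and the C5 alkoxide closes on C4 with allylic transposition. This known endoperoxide-to-vinyl-oxirane conversion fixes both the position and the face of the oxirane.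

Step 16. The aldehyde's own facial bias may erode the reagent control, and the boron Lewis acid may open the vinyl oxirane. The fallback sets out from 22 and returns at 27, and changes the order so that the oxirane is introduced last. The same diisopinocampheylboron enolate aldol is run on the oxirane-free aldehyde 22 to give the dienyl hydroxy ketone F9, whose diastereomers are separated if needed. Dimethyldioxirane epoxidation of F9 under the conditions of step 15 then gives 27.

**Further compounds**

F1 | step 10 | tert-butyl{[(2S,3E,5Z)-6-iodo-4-methylhepta-3,5-dien-2-yl]oxy}diphenylsilane | C/C(I)=C/C(C)=C/[C@H](C)O[Si](c1ccccc1)(c1ccccc1)C(C)(C)C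
F2 | step 10 | tert-butyl{[(2S,3E,5E)-4-methyl-6-(4,4,5,5-tetramethyl-1,3,2-dioxaborolan-2-yl)hepta-3,5-dien-2-yl]oxy}diphenylsilane (boron cis to the dienyl chain) | C/C(B1OC(C)(C)C(C)(C)O1)=C/C(C)=C/[C@H](C)O[Si](c1ccccc1)(c1ccccc1)C(C)(C)C
F3 | step 10 | (2E)-3-iodo-2-methylprop-2-enal | O=C/C(C)=C/I
F4 | step 10 | methyl (6E)-5-hydroxy-7-iodo-2,4,6-trimethyl-3-oxohept-6-enoate | COC(=O)C(C)C(=O)C(C)C(O)/C(C)=C/I
F5 | step 10 | methyl (6E)-7-iodo-2,4,6-trimethyl-3,5-dioxohept-6-enoate | COC(=O)C(C)C(=O)C(C)C(=O)/C(C)=C/I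
F6 | step 10 | 4-hydroxy-6-[(1E)-1-iodoprop-1-en-2-yl]-3,5-dimethyl-2H-pyran-2-one | O=C1OC(/C(C)=C/I)=C(C)C(O)=C1C
F7 | step 10 | 6-[(1E)-1-iodoprop-1-en-2-yl]-2-methoxy-3,5-dimethyl-4H-pyran-4-one | COc1oc(/C(C)=C/I)c(C)c(=O)c1C
F8 | step 15 | endoperoxide of 22 (2,3-dioxabicyclo[2.2.2]oct-5-ene; O–O bridge across C2 and C5 on the face opposite the pyranone and the side chain) | C=C(C=O)[C@H]1[C@@]2(C)C=C(C)[C@H](OO2)[C@@]1(C)c1oc(OC)c(C)c(=O)c1C
F9 | step 16 | 6-[(1R,6R)-6-[(3R,4R)-3-hydroxy-4-methyl-5-oxohept-1-en-2-yl]-1,3,5-trimethylcyclohexa-2,4-dien-1-yl]-2-methoxy-3,5-dimethyl-4H-pyran-4-one | C=C([C@H](O)[C@@H](C)C(=O)CC)[C@H]1C(C)=CC(C)=C[C@@]1(C)c1oc(OC)c(C)c(=O)c1C
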